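**Retrosynthetic overview**

1. The acrylic acid is made last: 16 ⇐ enal 15 ⇐ aldehyde 13 (α-methylenation, then aldehyde to acid), so no Michael acceptor is present while the side chain is attached.
2. Side chain: the C1′–C2′ bond comes from the C5 bromomethyl arm of oxane 8 and the α-anion of (2E,6E)-farnesyl phenyl sulfone; palladium/hydride then removes the sulfonyl group and reduces the ester arm.
3. Enabling feature: C5 carries two CH2 arms, ring C6 (bound to O1) and side-chain C1′. Tying C1′ to O1 as well gives the four-membered ring O1–C6–C5–C1′ (a 3-substituted oxetane) in which C5 is not yet a stereocentre, with C4–C3–C2 attached as an (E)-enoate tether.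
4. Ring formation: the oxane is the only ring made, once, from the oxetane of 6. Catalytic enantioselective bromide opening of O1–C1′ sets C5, then O1 closes on C2 by oxa-Michael addition and sets C2 trans to C5; ring O1–C6–C5–C1′ becomes ring O1–C2–C3–C4–C5–C6.
5. Oxetane enoate 6 comes from 3-iodooxetane, methyl acrylate and a stabilised Wittig ylide.

Key step: step 3

Remark: oxane atoms are numbered O1, C2 (acrylic acid carbon), C3, C4, C5 (side-chain carbon), C6, and side-chain carbons C1′ onward from C5; both enantiomers of the squaramide catalyst class are taken to be accessible, and the one that leads to (6R)-7 is used.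

**Route**

Step 1
Reactants: 1 3-iodooxetane; 2 methyl acrylate
Product: 3 methyl 3-(oxetan-3-yl)propanoate
Conditions: (Me3Si)3SiH, AIBN (cat.), 2 in excess, PhMe, 80 °C
Reagents that add atoms: none
Why: Giese radical conjugate addition, in which the silyl radical abstracts iodine from 1, the nucleophilic oxetan-3-yl radical adds to the β-carbon of the acrylate and the α-ester radical is reduced by the silane; no stereocentre is formed.

Step 2
Reactants: 3 methyl 3-(oxetan-3-yl)propanoate; 4 methyl (triphenylphosphoranylidene)acetate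
Product: 6 methyl (2E)-5-(oxetan-3-yl)pent-2-enoate, via 3-(oxetan-3-yl)propanal 5 (not isolated)
Conditions: i-Bu2AlH, CH2Cl2, −78 °C; then 4, −78 °C to rt
Reagents that add atoms: none
Why: Partial reduction of the methyl ester to the aluminium hemiacetal at low temperature followed by in situ Wittig olefination with the stabilised ylide, which should give the (E)-enoate; the oxetane is inert to both reagents under these conditions.

Step 3
Reactants: 6 methyl (2E)-5-(oxetan-3-yl)pent-2-enoate
Product: 8 methyl 2-[(2S,5R)-5-(bromomethyl)oxan-2-yl]acetate, via silyl ether bromide 7 (not isolated)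
Conditions: chiral arylpyrrolidine squaramide hydrogen-bond-donor catalyst (5 mol %), Me3SiBr, t-BuOMe, −78 °C; then Bu4NF, THF, −78 to 0 °C
Reagents that add atoms: bromotrimethylsilane C[Si](C)(C)Br
Why: Mechanism: the squaramide binds the bromide of Me3SiBr, the silylated oxetanium ion of 6 is opened by SN2 attack of the catalyst-bound bromide on one of the two enantiotopic CH2–O carbons to give silyl ether 7, in which O1 stays on C6 and the attacked carbon has become the bromomethyl arm C1′; fluoride then frees the C6 alkoxide, which adds to C2 of the enoate by 6-exo-trig oxa-Michael addition, so that the four-membered ring O1–C6–C5–C1′ is exchanged for the six-membered ring O1–C2–C3–C4–C5–C6. The closest known reaction types are the hydrogen-bond-donor-catalysed enantioselective addition of Me3SiBr to 3-substituted oxetanes and the fluoride-triggered desilylation/oxa-Michael closure of hydroxy enoates to oxanes, both used here on their usual substrate classes and only run in one flask. C5 is set by the catalyst through discrimination of the two enantiotopic arms and is not touched afterwards; C2 is set in the ring closure through a chair transition state with the C5 bromomethyl group and the enoate arm both equatorial, which should favour the 2,5-trans isomer, and this preference is reinforced because the oxa-Michael addition is reversible and the trans isomer is the diequatorial one. The step needs chemoselectivity of Me3SiBr for the strained ether over the enoate, secured by the ring strain and Lewis basicity of the oxetane at −78 °C, and in the second stage 6-exo-trig conjugate addition in preference to 4-exo-tet re-closure on the CH2Br carbon, secured by the much faster formation of the six-membered ring on the activated alkene at or below 0 °C. Release of the oxetane ring strain drives the whole step, which turns an achiral three-step precursor into the ring, both stereocentres and the handle for the side chain.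

Step 4
Reactants: 9 (2E,6E)-farnesyl bromide
Product: 10 (2E,6E)-farnesyl phenyl sulfone
Conditions: PhSO2Na, DMF, rt
Reagents that add atoms: sodium benzenesulfinate [Na+].[O-]S(=O)c1ccccc1
Why: SN2 displacement of the primary allylic bromide by the sulfur atom of the sulfinate, which should proceed without allylic transposition and keep the 2E,6E geometry.

Step 5
Reactants: 10 (2E,6E)-farnesyl phenyl sulfone; 8 methyl 2-[(2S,5R)-5-(bromomethyl)oxan-2-yl]acetate
Product: 11 methyl 2-[(2S,5S)-5-[(3E,7E)-4,8,12-trimethyl-2-(phenylsulfonyl)trideca-3,7,11-trien-1-yl]oxan-2-yl]acetate (both epimers at the sulfonyl-bearing carbon; the C5 descriptor changes by priority only)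
Conditions: 10, n-BuLi, THF/HMPA, −78 °C; then 8, −78 to −20 °C
Reagents that add atoms: none
Why: Alkylation of a sulfonyl-stabilised allyl anion, which reacts at its α-carbon so that the C1′–C2′ bond forms without touching the (E)-trisubstituted alkenes; the anion is too weakly basic to enolise the ester, the ring stereocentres are remote from the reacting carbon, and the new sulfonyl-bearing centre is removed in step 6.

Step 6
Reactants: 11 methyl 2-[(2S,5S)-5-[(3E,7E)-4,8,12-trimethyl-2-(phenylsulfonyl)trideca-3,7,11-trien-1-yl]oxan-2-yl]acetate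
Product: 12 2-[(2S,5R)-5-[(3E,7E)-4,8,12-trimethyltrideca-3,7,11-trien-1-yl]oxan-2-yl]ethan-1-ol
Conditions: PdCl2(dppp) (5 mol %), LiBHEt3 (excess), THF, 0 °C to rt
Reagents that add atoms: none
Why: Zerovalent palladium formed in situ ionises the allylic C–S bond and hydride is delivered to the less substituted allyl terminus, a reductive desulfonylation known to keep the position and E geometry of prenyl-type alkenes, while the excess hydride reduces the methyl ester to the primary alcohol needed for the end game in the same operation.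

Step 7
Reactants: 12 2-[(2S,5R)-5-[(3E,7E)-4,8,12-trimethyltrideca-3,7,11-trien-1-yl]oxan-2-yl]ethan-1-ol
Product: 13 [(2S,5R)-5-[(3E,7E)-4,8,12-trimethyltrideca-3,7,11-trien-1-yl]oxan-2-yl]acetaldehyde
Conditions: Dess–Martin periodinane, NaHCO3, CH2Cl2, 0 °C to rt
Reagents that add atoms: none
Why: Dess–Martin oxidation of a primary alcohol to the aldehyde under buffered conditions that should leave the trisubstituted alkenes and the C2 stereocentre untouched.

Step 8
Reactants: 13 [(2S,5R)-5-[(3E,7E)-4,8,12-trimethyltrideca-3,7,11-trien-1-yl]oxan-2-yl]acetaldehyde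
Product: 15 2-[(2S,5R)-5-[(3E,7E)-4,8,12-trimethyltrideca-3,7,11-trien-1-yl]oxan-2-yl]prop-2-enal, via Mannich base 14 (not isolated)
Conditions: CH2=NMe2 I (Eschenmoser's salt), Et3N, CH2Cl2, rt
Reagents that add atoms: N,N-dimethylmethyleneiminium iodide C=[N+](C)C.[I-]
Why: Mannich reaction of the aldehyde enol with the iminium salt followed by base-assisted elimination of dimethylamine (α-methylenation of an aldehyde); once the α-carbon is sp2 the C2 stereocentre can no longer be lost by β-elimination of the ring oxygen.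

Step 9
Reactants: 15 2-[(2S,5R)-5-[(3E,7E)-4,8,12-trimethyltrideca-3,7,11-trien-1-yl]oxan-2-yl]prop-2-enal
Product: 16 2-[(2S,5R)-5-[(3E,7E)-4,8,12-trimethyltrideca-3,7,11-trien-1-yl]oxan-2-yl]prop-2-enoic acid
Conditions: NaClO2, NaH2PO4, 2-methyl-2-butene (large excess), t-BuOH/H2O, 0 °C to rt
Reagents that add atoms: sodium chlorite [Na+].[O-]Cl=O
Why: Pinnick oxidation of the 2-substituted acrolein to the acrylic acid, in which the excess 2-methyl-2-butene removes hypochlorous acid before it can attack the trisubstituted alkenes of the side chain; no stereocentre is affected.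

**Compound list**

1 | 3-iodooxetane | IC1COC1 | starting material
2 | methyl acrylate | C=CC(=O)OC | starting material
3 | methyl 3-(oxetan-3-yl)propanoate | COC(=O)CCC1COC1 | intermediate
4 | methyl (triphenylphosphoranylidene)acetate | COC(=O)C=P(c1ccccc1)(c1ccccc1)c1ccccc1 | starting material
5 | 3-(oxetan-3-yl)propanal | O=CCCC1COC1 | intermediate (not isolated)
6 | methyl (2E)-5-(oxetan-3-yl)pent-2-enoate | COC(=O)/C=C/CCC1COC1 | intermediate
7 | methyl (2E,6R)-6-(bromomethyl)-7-[(trimethylsilyl)oxy]hept-2-enoate | COC(=O)/C=C/CC[C@@H](CBr)CO[Si](C)(C)C | intermediate (not isolated)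
8 | methyl 2-[(2S,5R)-5-(bromomethyl)oxan-2-yl]acetate (2,5-trans) | COC(=O)C[C@@H]1CC[C@@H](CBr)CO1 | intermediate
9 | (2E,6E)-farnesyl bromide, (2E,6E)-1-bromo-3,7,11-trimethyldodeca-2,6,10-triene | CC(C)=CCC/C(C)=C/CC/C(C)=C/CBr | starting material
10 | (2E,6E)-farnesyl phenyl sulfone, {[(2E,6E)-3,7,11-trimethyldodeca-2,6,10-trien-1-yl]sulfonyl}benzene | CC(C)=CCC/C(C)=C/CC/C(C)=C/CS(=O)(=O)c1ccccc1 | intermediate
11 | methyl 2-[(2S,5S)-5-[(3E,7E)-4,8,12-trimethyl-2-(phenylsulfonyl)trideca-3,7,11-trien-1-yl]oxan-2-yl]acetate, both epimers at the sulfonyl-bearing carbon | COC(=O)C[C@@H]1CC[C@@H](CC(/C=C(\C)CC/C=C(\C)CCC=C(C)C)S(=O)(=O)c2ccccc2)CO1 | intermediate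
12 | 2-[(2S,5R)-5-[(3E,7E)-4,8,12-trimethyltrideca-3,7,11-trien-1-yl]oxan-2-yl]ethan-1-ol | OCC[C@@H]1CC[C@@H](CC/C=C(\C)CC/C=C(\C)CCC=C(C)C)CO1 | intermediate
13 | [(2S,5R)-5-[(3E,7E)-4,8,12-trimethyltrideca-3,7,11-trien-1-yl]oxan-2-yl]acetaldehyde | O=CC[C@@H]1CC[C@@H](CC/C=C(\C)CC/C=C(\C)CCC=C(C)C)CO1 | intermediate
14 | 3-(dimethylamino)-2-[(2S,5R)-5-[(3E,7E)-4,8,12-trimethyltrideca-3,7,11-trien-1-yl]oxan-2-yl]propanal, both epimers at C2 of the propanal | CN(C)CC(C=O)[C@@H]1CC[C@@H](CC/C=C(\C)CC/C=C(\C)CCC=C(C)C)CO1 | intermediate (not isolated)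
15 | 2-[(2S,5R)-5-[(3E,7E)-4,8,12-trimethyltrideca-3,7,11-trien-1-yl]oxan-2-yl]prop-2-enal | C=C(C=O)[C@@H]1CC[C@@H](CC/C=C(\C)CC/C=C(\C)CCC=C(C)C)CO1 | intermediate
16 | 2-[(2S,5R)-5-[(3E,7E)-4,8,12-trimethyltrideca-3,7,11-trien-1-yl]oxan-2-yl]prop-2-enoic acid | C=C(C(=O)O)[C@@H]1CC[C@@H](CC/C=C(\C)CC/C=C(\C)CCC=C(C)C)CO1 | target

**Step count and risks**

Total step count: 9. Longest linear sequence: 8 steps (steps 1, 2, 3, 5, 6, 7, 8, 9; step 4 prepares the sulfone partner).

Steps most likely to fail:

Step 3. The two enantiotopic CH2–O arms may be discriminated poorly when the 3-substituent of the oxetane is a flexible alkyl chain, which would erode the C5 configuration. In the second stage the bromo alkoxide may return to the oxetane by 4-exo-tet displacement, or the ring closure may show an incomplete trans preference. The fallback sets out from 3 and comes back at 8; it moves stereocontrol from the catalyst to a preset carbinol centre at C2. Crossed Claisen condensation of 3 with the lithium enolate of methyl acetate (LDA, MeOAc, THF, −78 °C) should give the β-keto ester methyl 3-oxo-5-(oxetan-3-yl)pentanoate F1. Asymmetric hydrogenation with RuCl2[(S)-BINAP] (H2, MeOH) should give methyl (3S)-3-hydroxy-5-(oxetan-3-yl)pentanoate F2. Camphorsulfonic acid (cat., CH2Cl2, 0 °C) should then let the C3 hydroxyl open the oxetane by 6-exo-tet attack on one CH2–O carbon, through a chair in which the ester arm is equatorial and the departing CH2–O arm is held equatorial by the four-membered ring. This gives the trans oxane alcohol methyl 2-[(2S,5S)-5-(hydroxymethyl)oxan-2-yl]acetate F3, again a four- to six-membered ring change, now with the carbinol oxygen as ring oxygen. Appel bromination (CBr4, PPh3, CH2Cl2, 0 °C) converts F3 into 8.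

Step 5. SN2 attack at the β-branched primary bromide may be slow, so that acylation of the sulfonyl carbanion by the methyl ester or E2 elimination to the exocyclic alkene competes. The fallback sets out from 8 and comes back at 12, bypassing step 6; it reverses the polarity of the coupling. Reduction of the ester (LiBH4, THF, 0 °C) should give 2-[(2S,5R)-5-(bromomethyl)oxan-2-yl]ethan-1-ol F4, and silylation (TBSCl, imidazole, DMF) the silyl ether tert-butyl{2-[(2S,5R)-5-(bromomethyl)oxan-2-yl]ethoxy}dimethylsilane F5. Magnesium insertion (Mg, THF) gives the Grignard reagent bromo{[(3R,6S)-6-(2-{[tert-butyl(dimethyl)silyl]oxy}ethyl)oxan-3-yl]methyl}magnesium F6. Coupling with 9 under Li2CuCl4 catalysis (THF, −10 °C) should occur by SN2 at the primary allylic carbon and give tert-butyldimethyl{2-[(2S,5R)-5-[(3E,7E)-4,8,12-trimethyltrideca-3,7,11-trien-1-yl]oxan-2-yl]ethoxy}silane F7. Bu4NF (THF) then releases 12.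

Step 8. The enol of the β-alkoxy aldehyde may undergo β-elimination of the ring oxygen (retro-oxa-Michael ring opening) under amine base before the Mannich capture, with loss of the ring or of the C2 configuration. The fallback sets out from 13 and comes back at 16; it carries out the methylenation at the ester oxidation level through a low-temperature lithium enolate. Oxidation of 13 (NaClO2, NaH2PO4, 2-methyl-2-butene) should give [(2S,5R)-5-[(3E,7E)-4,8,12-trimethyltrideca-3,7,11-trien-1-yl]oxan-2-yl]acetic acid F8, and Me3SiCHN2 (MeOH/PhMe) its methyl ester, methyl [(2S,5R)-5-[(3E,7E)-4,8,12-trimethyltrideca-3,7,11-trien-1-yl]oxan-2-yl]acetate F9. Enolisation with LDA (THF, −78 °C) and trapping with Eschenmoser's salt should give the amino ester methyl 3-(dimethylamino)-2-[(2S,5R)-5-[(3E,7E)-4,8,12-trimethyltrideca-3,7,11-trien-1-yl]oxan-2-yl]propanoate F10. MeI (MeOH) gives the quaternary salt 3-methoxy-N,N,N-trimethyl-3-oxo-2-[(2S,5R)-5-[(3E,7E)-4,8,12-trimethyltrideca-3,7,11-trien-1-yl]oxan-2-yl]propan-1-aminium iodide F11, and DBU (CH2Cl2) eliminates trimethylamine to give methyl 2-[(2S,5R)-5-[(3E,7E)-4,8,12-trimethyltrideca-3,7,11-trien-1-yl]oxan-2-yl]prop-2-enoate F12. LiOH (THF/H2O) hydrolyses F12 to 16.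

Further compounds
F1 | step 3 | methyl 3-oxo-5-(oxetan-3-yl)pentanoate | COC(=O)CC(=O)CCC1COC1
F2 | step 3 | methyl (3S)-3-hydroxy-5-(oxetan-3-yl)pentanoate | COC(=O)C[C@@H](O)CCC1COC1
F3 | step 3 | methyl 2-[(2S,5S)-5-(hydroxymethyl)oxan-2-yl]acetate | COC(=O)C[C@@H]1CC[C@@H](CO)CO1
F4 | step 5 | 2-[(2S,5R)-5-(bromomethyl)oxan-2-yl]ethan-1-ol | OCC[C@@H]1CC[C@@H](CBr)CO1
F5 | step 5 | tert-butyl{2-[(2S,5R)-5-(bromomethyl)oxan-2-yl]ethoxy}dimethylsilane | CC(C)(C)[Si](C)(C)OCC[C@@H]1CC[C@@H](CBr)CO1
F6 | step 5 | bromo{[(3R,6S)-6-(2-{[tert-butyl(dimethyl)silyl]oxy}ethyl)oxan-3-yl]methyl}magnesium | CC(C)(C)[Si](C)(C)OCC[C@@H]1CC[C@@H](C[Mg]Br)CO1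
F7 | step 5 | tert-butyldimethyl{2-[(2S,5R)-5-[(3E,7E)-4,8,12-trimethyltrideca-3,7,11-trien-1-yl]oxan-2-yl]ethoxy}silane | CC(C)(C)[Si](C)(C)OCC[C@@H]1CC[C@@H](CC/C=C(\C)CC/C=C(\C)CCC=C(C)C)CO1
F8 | step 8 | [(2S,5R)-5-[(3E,7E)-4,8,12-trimethyltrideca-3,7,11-trien-1-yl]oxan-2-yl]acetic acid | OC(=O)C[C@@H]1CC[C@@H](CC/C=C(\C)CC/C=C(\C)CCC=C(C)C)CO1
F9 | step 8 | methyl [(2S,5R)-5-[(3E,7E)-4,8,12-trimethyltrideca-3,7,11-trien-1-yl]oxan-2-yl]acetate | COC(=O)C[C@@H]1CC[C@@H](CC/C=C(\C)CC/C=C(\C)CCC=C(C)C)CO1
F10 | step 8 | methyl 3-(dimethylamino)-2-[(2S,5R)-5-[(3E,7E)-4,8,12-trimethyltrideca-3,7,11-trien-1-yl]oxan-2-yl]propanoate | COC(=O)C(CN(C)C)[C@@H]1CC[C@@H](CC/C=C(\C)CC/C=C(\C)CCC=C(C)C)CO1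
F11 | step 8 | 3-methoxy-N,N,N-trimethyl-3-oxo-2-[(2S,5R)-5-[(3E,7E)-4,8,12-trimethyltrideca-3,7,11-trien-1-yl]oxan-2-yl]propan-1-aminium iodide | COC(=O)C(C[N+](C)(C)C)[C@@H]1CC[C@@H](CC/C=C(\C)CC/C=C(\C)CCC=C(C)C)CO1.[I-]
F12 | step 8 | methyl 2-[(2S,5R)-5-[(3E,7E)-4,8,12-trimethyltrideca-3,7,11-trien-1-yl]oxan-2-yl]prop-2-enoate | COC(=O)C(=C)[C@@H]1CC[C@@H](CC/C=C(\C)CC/C=C(\C)CCC=C(C)C)CO1
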